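**Plan**
- Retrosynthesis first cuts the biaryl bond between pyrrole C3 and C3 of one 5-bromoindole, leaving a 3-hydroxypyrrole-2-carboxylate and free 5-bromoindole. It then cuts the pyrrole C2–C3 bond (Dieckmann) and the N1–C5 bond (enamine condensation).
- Forward: both indole rings are bought intact. The chain MeO2C–C(indolyl)=CH–NH–CH(CO2Me)2 is assembled, the pyrrole ring is closed as its 3-hydroxy derivative, and the second indole is joined last.
- Enabling feature: C2–C3(OH) of the pyrrole ring is the enol of a cyclic β-keto ester, so protonation at C2 turns pyrrole C3 into a carbonyl-type carbon. The unfunctionalised C3–H of 5-bromoindole (enamine β-carbon of its five-membered ring) attacks there, and loss of water restores the aromatic pyrrole.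
- No halogen, boron or metal is needed at either coupling site, so both aryl bromides and all three N–H groups pass through unprotected.
- Stereochemistry: the target is achiral and has no stereocentre; the transient sp3 centres are erased on aromatisation.

Key step: step 4

Remark: compounds 1, 4 and 8 are taken as commercial; the enol and enamine geometries drawn are the hydrogen-bonded ones and have no bearing on the outcome.

**Step 1**
Reactants: 1 2-(5-bromo-1H-indol-3-yl)acetic acid
Product: 2 methyl 2-(5-bromo-1H-indol-3-yl)acetate
Conditions: MeOH, H2SO4 (cat.), reflux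
Reagents that add atoms: methanol CO
Why: Fischer esterification in excess methanol; the indole N–H and the aryl bromide are inert to catalytic acid.

**Step 2**
Reactants: 2 methyl 2-(5-bromo-1H-indol-3-yl)acetate
Product: 3 methyl (2Z)-2-(5-bromo-1H-indol-3-yl)-3-hydroxyprop-2-enoate
Conditions: NaH (3 equiv), HCO2Me (5 equiv), THF, 0 °C to rt; then 1 M HCl
Reagents that add atoms: methyl formate COC=O
Why: Crossed Claisen condensation (α-formylation) of the arylacetate with non-enolisable methyl formate, pulled forward by the stabilised sodium enolate of 3, while the excess NaH only holds the indole as its indolide, which is re-protonated (and freed of any N-formyl group by methoxide) on work-up.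

**Step 3**
Reactants: 3 methyl (2Z)-2-(5-bromo-1H-indol-3-yl)-3-hydroxyprop-2-enoate; 4 dimethyl 2-aminomalonate hydrochloride
Product: 7 methyl 4-(5-bromo-1H-indol-3-yl)-3-hydroxy-1H-pyrrole-2-carboxylate, via malonate enamine 5 (not isolated), via Dieckmann diester 6 (not isolated)
Conditions: MeOH, rt; then NaOMe (4 equiv), reflux; then aq. HCl to pH 5
Reagents that add atoms: none
Why: The amine of 4 condenses with the hydroxymethylene group of 3 to the push–pull enamine 5, NaOMe closes the ring by Dieckmann condensation of the malonate carbanion onto the cis ester to give 6, and methoxide then removes one geminal ester as dimethyl carbonate in a retro-Claisen step because the leaving group is the aromatic 3-oxidopyrrole, a long-established entry to 3-hydroxypyrrole-2-carboxylates.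

**Step 4**
Reactants: 7 methyl 4-(5-bromo-1H-indol-3-yl)-3-hydroxy-1H-pyrrole-2-carboxylate; 8 5-bromo-1H-indole
Product: 11 methyl 3,4-bis(5-bromo-1H-indol-3-yl)-1H-pyrrole-2-carboxylate, via keto tautomer 9 (not isolated), via tertiary carbinol 10 (not isolated)
Conditions: 8 (3 equiv), TfOH (10 mol %), HFIP, 50 °C
Reagents that add atoms: none
Why: Proposed new method: acid should shift enol 7 to its C2-protonated keto form 9 (O-protonated, a vinylogous acyliminium ion) in which pyrrole C3 is a carbonyl-type carbon, and C3 of 8, the enamine β-carbon and most nucleophilic position of that ring, should add there in a Friedel–Crafts hydroxyalkylation to give carbinol 10. Ionisation of the tertiary C3–OH, stabilised by the new indolyl group and by the N1–C5=C4 enamine, gives a 2H-pyrrolium (azafulvenium) ion, and loss of the C2 proton, acidified by the ester, restores the aromatic pyrrole, so the dehydration is irreversible and drives the sequence. The closest known reaction types are the acid-catalysed dehydrative alkenylation of indoles with β-keto esters and other 1,3-dicarbonyl compounds and the Bucherer-type replacement of hydroxyl by amines in tautomerisable hydroxy-arenes and 3-hydroxy-heteroarene-2-carboxylates. No ring is closed and no stereocentre remains, since the two transient sp3 centres of 10 (C2 and C3) are flattened on aromatisation. The step needs C3 rather than N1 or C2 attack by the indole, which the free C3–H of the 3-unsubstituted ring secures, and 1,2- rather than 1,4-attack on the pyrrolone, which is secured because an adduct at C5 has no leaving group and reverts while only the C3 adduct can drain to an aromatic product. The 3-substituted indole already present in 7 is a poorer nucleophile than 8, which is used in excess.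

**Compound list**
1 | 2-(5-bromo-1H-indol-3-yl)acetic acid | OC(=O)Cc1c[nH]c2ccc(Br)cc12 | starting material
2 | methyl 2-(5-bromo-1H-indol-3-yl)acetate | COC(=O)Cc1c[nH]c2ccc(Br)cc12 | intermediate
3 | methyl (2Z)-2-(5-bromo-1H-indol-3-yl)-3-hydroxyprop-2-enoate (enol form of the α-formyl ester) | COC(=O)/C(=C\O)c1c[nH]c2ccc(Br)cc12 | intermediate
4 | dimethyl 2-aminomalonate hydrochloride | COC(=O)C(N)C(=O)OC.Cl | starting material
5 | dimethyl 2-{[(1Z)-2-(5-bromo-1H-indol-3-yl)-3-methoxy-3-oxoprop-1-en-1-yl]amino}propanedioate | COC(=O)/C(=C\NC(C(=O)OC)C(=O)OC)c1c[nH]c2ccc(Br)cc12 | intermediate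
6 | dimethyl 4-(5-bromo-1H-indol-3-yl)-3-oxo-1,3-dihydro-2H-pyrrole-2,2-dicarboxylate | COC(=O)C1(C(=O)OC)NC=C(c2c[nH]c3ccc(Br)cc23)C1=O | intermediate
7 | methyl 4-(5-bromo-1H-indol-3-yl)-3-hydroxy-1H-pyrrole-2-carboxylate | COC(=O)c1[nH]cc(-c2c[nH]c3ccc(Br)cc23)c1O | intermediate
8 | 5-bromo-1H-indole | Brc1ccc2[nH]ccc2c1 | starting material
9 | methyl 4-(5-bromo-1H-indol-3-yl)-3-oxo-2,3-dihydro-1H-pyrrole-2-carboxylate (keto tautomer of 7; C2 racemic, transient) | COC(=O)C1NC=C(c2c[nH]c3ccc(Br)cc23)C1=O | intermediate
10 | methyl 3,4-bis(5-bromo-1H-indol-3-yl)-3-hydroxy-2,3-dihydro-1H-pyrrole-2-carboxylate (mixture of diastereomers, transient) | COC(=O)C1NC=C(c2c[nH]c3ccc(Br)cc23)C1(O)c1c[nH]c2ccc(Br)cc12 | intermediate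
11 | methyl 3,4-bis(5-bromo-1H-indol-3-yl)-1H-pyrrole-2-carboxylate | COC(=O)c1[nH]cc(-c2c[nH]c3ccc(Br)cc23)c1-c1c[nH]c2ccc(Br)cc12 | target

**Total step count:** 4 steps.
**Longest linear sequence:** 4 steps (1 → 2 → 3 → 7 → 11); 4 and 8 enter as bought.

**Steps most likely to fail**

Step 4 (Proposed new method). The keto tautomer may be too sparsely populated, the indole may self-oligomerise under acid, or reversible attack at C5 with ring opening may outrun the productive addition–dehydration. The fallback makes the same bond at the ketone oxidation level by known chemistry and sets out from 1 and 8. Acid 1 is converted with oxalyl chloride (cat. DMF, CH2Cl2, 0 °C) into 2-(5-bromo-1H-indol-3-yl)acetyl chloride F1, used at once. F1 acylates 8 at C3 under Et2AlCl (CH2Cl2, 0 °C, Friedel–Crafts acylation of an N–H indole) to give 1,2-bis(5-bromo-1H-indol-3-yl)ethan-1-one F2. Condensation of its activated CH2 with tert-butoxybis(dimethylamino)methane (DMF, 80 °C) should give (2E)-1,2-bis(5-bromo-1H-indol-3-yl)-3-(dimethylamino)prop-2-en-1-one F3. Glycine methyl ester hydrochloride with NaOMe in MeOH at reflux exchanges the dimethylamino group to give methyl N-[(1Z)-2,3-bis(5-bromo-1H-indol-3-yl)-3-oxoprop-1-en-1-yl]glycinate F4. The glycine CH2 of F4 then closes onto the ketone (intramolecular aldol) to give carbinol 10, where the fallback comes back to the route; under the basic conditions 10 loses water to give 11.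

Step 3. Deprotonation of the enamine N–H may deactivate the acrylate ester towards C-acylation, the enamine may revert by methanolysis before it cyclises, or the demethoxycarbonylation may stall. The fallback builds the same hydroxypyrrole by an aza-Michael/Dieckmann/sulfinate-elimination sequence and sets out from 2. α-Methylenation with paraformaldehyde (K2CO3, n-Bu4NI cat., DMF, 60 °C) gives methyl 2-(5-bromo-1H-indol-3-yl)prop-2-enoate F5. Methyl N-tosylglycinate with KOt-Bu in THF adds to F5 to give methyl 2-(5-bromo-1H-indol-3-yl)-3-[N-(2-methoxy-2-oxoethyl)-4-methylbenzenesulfonamido]propanoate F6. F6 closes under the same base (Dieckmann; the enolisable 3-oxo-2-ester is the thermodynamic product) to methyl 4-(5-bromo-1H-indol-3-yl)-1-(4-methylbenzenesulfonyl)-3-oxopyrrolidine-2-carboxylate F7. DBU in THF eliminates p-toluenesulfinate to give methyl 3-(5-bromo-1H-indol-3-yl)-4-oxo-3,4-dihydro-2H-pyrrole-5-carboxylate F8, which tautomerises to 7, where the fallback comes back to the route.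

Step 2. The doubly deprotonated substrate may undergo N-formylation in competition with incomplete C-formylation, or retro-Claisen deformylation on work-up. The fallback replaces the anionic Claisen condensation by a neutral aminomethylenation that never forms the indolide and sets out from 2. Heating with tert-butoxybis(dimethylamino)methane (DMF, 80 °C) should give methyl (2E)-2-(5-bromo-1H-indol-3-yl)-3-(dimethylamino)prop-2-enoate F9. Acid-promoted amine exchange of F9 with 4 (MeOH–AcOH, rt) gives enamine 5, where the fallback comes back to the route, and NaOMe then carries 5 on as in step 3.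

**Further compounds**
F1 | step 4 | 2-(5-bromo-1H-indol-3-yl)acetyl chloride | O=C(Cl)Cc1c[nH]c2ccc(Br)cc12
F2 | step 4 | 1,2-bis(5-bromo-1H-indol-3-yl)ethan-1-one | O=C(Cc1c[nH]c2ccc(Br)cc12)c1c[nH]c2ccc(Br)cc12
F3 | step 4 | (2E)-1,2-bis(5-bromo-1H-indol-3-yl)-3-(dimethylamino)prop-2-en-1-one | CN(C)/C=C(\c1c[nH]c2ccc(Br)cc12)C(=O)c1c[nH]c2ccc(Br)cc12
F4 | step 4 | methyl N-[(1Z)-2,3-bis(5-bromo-1H-indol-3-yl)-3-oxoprop-1-en-1-yl]glycinate | COC(=O)CN/C=C(/c1c[nH]c2ccc(Br)cc12)C(=O)c1c[nH]c2ccc(Br)cc12
F5 | step 3 | methyl 2-(5-bromo-1H-indol-3-yl)prop-2-enoate | COC(=O)C(=C)c1c[nH]c2ccc(Br)cc12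
F6 | step 3 | methyl 2-(5-bromo-1H-indol-3-yl)-3-[N-(2-methoxy-2-oxoethyl)-4-methylbenzenesulfonamido]propanoate (racemic) | COC(=O)CN(CC(C(=O)OC)c1c[nH]c2ccc(Br)cc12)S(=O)(=O)c1ccc(C)cc1
F7 | step 3 | methyl 4-(5-bromo-1H-indol-3-yl)-1-(4-methylbenzenesulfonyl)-3-oxopyrrolidine-2-carboxylate (mixture of diastereomers) | COC(=O)C1N(S(=O)(=O)c2ccc(C)cc2)CC(c2c[nH]c3ccc(Br)cc23)C1=O
F8 | step 3 | methyl 3-(5-bromo-1H-indol-3-yl)-4-oxo-3,4-dihydro-2H-pyrrole-5-carboxylate (racemic) | COC(=O)C1=NCC(c2c[nH]c3ccc(Br)cc23)C1=O
F9 | step 2 | methyl (2E)-2-(5-bromo-1H-indol-3-yl)-3-(dimethylamino)prop-2-enoate | COC(=O)/C(=C/N(C)C)c1c[nH]c2ccc(Br)cc12
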